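## Structural features

The target 18, [(2R,3S,4R)-4-[(S)-acetyloxy(4-methoxyphenyl)methyl]-2-(4-hydroxyphenyl)oxolan-3-yl]methyl acetate, is a monocyclic oxolane with ring atoms O1, C2, C3, C4 and C5, where C5 is an unsubstituted methylene. C2 carries the 4-hydroxyphenyl ring, C3 the acetoxymethyl carbon C6, and C4 the exocyclic carbon C7, which bears an acetate and the 4-methoxyphenyl ring. The three contiguous ring stereocentres are mutually trans (2,3-trans and 3,4-trans, so the C2 aryl and the C4 side chain are cis), and the fourth stereocentre, C7 (S), stands next to C4 outside the ring. This all-trans pattern is the thermodynamically preferred one, so C3 (and C2 if necessary) can be settled by equilibration once C4 is fixed. C4 in the absolute sense and the C4/C7 relationship have no such help and are the real difficulty. Fragile groups are the benzylic C2–O1 ether para to a free phenol, the ionisable p-methoxybenzylic acetate at C7, the two base-labile acetates, and the need to keep one aryl oxygen free while the other is methylated. The key step exploits the 1,3-relationship of O1 and C4 across C5: O1–C5–C4 with its C7 stub is an allyl alkoxide dipole, and C2–C3 with the branch C6 is the polarised alkene of an arylidene gem-dicarbonyl compound, so O1–C2 and C3–C4 close the oxolane ring in one operation.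

## Logic of the disconnections

18 to 17: the phenolic O–Si bond is cut last. A silyl ether is the only phenol mask that survives organometallic and hydride steps and still leaves under conditions harmless to two acetates; the forward step must use buffered fluoride.

17 to 16: both acyl C–O bonds at C6 and C7 are cut together. Installing the two identical acetates in one late operation means no acetate has to survive a nucleophile or a hydride; the demand is a diol with C7 already configured.

16 to 15: C6 is taken back to the C3 ester. The ester is the latent C6 alcohol and its own protecting group while C7 is built, so no free primary alcohol is present during the C7 oxidation and no protection pair is needed. The demand is an ester reduction that spares the aryl silyl ether.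

15 to 14: the C7–H bond is cut. Setting C7 by hydride delivery to a ketone allows reagent control; a Felkin–Anh analysis also favours the required (S) epimer for hydride addition but the wrong one for aryl addition to the aldehyde. The demand is face selectivity with the ester left alone.

14 to 10 and 11 (through 13 and 12): the C7–aryl bond is cut and the oxidation level adjusted. This splits off the anisyl ring as a commodity aryl bromide; the forward addition must select the aldehyde over the methyl ester and must not epimerise C4.

10 to 8 (through 9): the C7 carbonyl is traced to a vinyl group. The vinyl group is an inert formyl equivalent that the ring-forming step delivers directly; the cleavage must spare the electron-rich arene.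

8 to 6 (through 7): one carboxyl of the gem-dicarbonyl and the acylal bonds are restored. The symmetric gem-dicarbonyl makes the acceptor reactive and is pruned to one ester afterwards. C3 becomes stereogenic here, so the forward step must reach the all-trans isomer by equilibration without ring opening.

6 to 4 and 5: O1–C2 and C3–C4 are cut. One ring, two skeletal bonds and two stereocentres (C2, C4) come from an achiral acceptor and a racemic carbonate; the demand is ligand control of the allyl face, the 2,4-cis relationship, and attack at the internal allyl carbon.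

4 to 2 and 3: the C2=C3 bond is cut by a Knoevenagel retron, which needs only removal of water.

2 to 1: the O–Si bond is cut. The triisopropylsilyl group is chosen because in 4 the aryloxide is a vinylogous leaving group on silicon, and a smaller silyl group would be exposed to the alkoxide of the key step and to methoxide later.

## Other disconnections considered

Alternative 1: The cut is C2–C3. The diazo ester A2 would be decomposed by Rh2(O2CCPh3)4 (a divalent rhodium carboxylate), and the carbenoid at C3 would insert into the benzylic ether C2–H bond through a five-membered transition state to give A1.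
- In its favour: C4 and C7 are acyclic neighbours in A2 and can be set by auxiliary-controlled aldol chemistry before the ring exists. Absolute control then rests on stoichiometric, predictable chemistry and not on a ligand choice, which is better than the chosen plan. C7 also arrives with the right oxidation level and configuration, so the oxidation–reduction pair (steps 7 and 8) is not needed, again better.
- Equal: the C3 ester of A1 maps onto C6 exactly as in 15, and it can be equilibrated to the trans isomer in the same way.
- Against: the carbenoid is an alpha-alkyl diazo ester with a tertiary hydrogen on C4, so 1,2-hydride migration competes with insertion; the bulky carboxylate ligand is meant to suppress this, but it is the main doubt. The diazo group must be placed on a beta-branched ester, which adds activation and diazo-transfer steps.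
- Comparison: the insertion makes one ring bond in a concerted event, whereas the chosen step makes two in a polar stepwise annulation. A2 is estimated to need more steps than the whole chosen route before the ring is closed, so step economy is worse.

Alternative 2: The cuts are C2–C3 and C4–C5, with C5 attached to C7 in the precursor. SnCl4 would open the dioxolane A4 to an oxocarbenium ion at C2, which attacks C3 through a chair. A pinacol shift of C5 from C7 to C4 would then contract the ring and give the aryl ketone A3.
- In its favour: A4 is an acetal of 2, so the two aryl rings again enter separately. Two C–C bonds, the ring and three ring stereocentres form at once. C7 emerges as the ketone and C6 as a protected alcohol, so ozonolysis, aryl addition, oxidation and ester reduction are all avoided. On step economy this is clearly better than the chosen plan.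
- Equal: A3 has the same C7 ketone as 14, so the reduction problem of step 8 remains unchanged.
- Against: the cation at C4 would be secondary, and the allylic silyloxymethyl group makes the alkene less nucleophilic. The tertiary p-methoxyphenyl carbinol C–O bond can ionise on its own under SnCl4, and it is the only stereocentre carrying absolute information. Chirality transfer depends on the anisyl group preferring the equatorial site of the chair (A4 is drawn for that case). Two aryl silyl ethers must also survive a strong Lewis acid.
- Comparison: mechanistically it is a cationic cascade with a sacrificial stereocentre, whereas the chosen step is catalyst-controlled under nearly neutral conditions.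

Alternative 3: The cuts are O1–C2 and C4–C5. Sn(OTf)2 (divalent tin triflate) would open the C2–C4 bond of the donor–acceptor cyclopropane A6, and formaldehyde A7 would be inserted to give A5.
- In its favour: aryl-donor cyclopropanes are a well-behaved class for aldehyde annulation, and the electron-rich aryl group assists opening. The C3 stereocentre is carried through untouched, so absolute configuration does not rest on a ligand, which is equal or better. C6 is already an alcohol, which is better than carrying an ester.
- Against: A7 is an awkward carbonyl partner with no substituent to organise the transition state. An invertive opening at C2 means the 2,3-trans product requires the cis-cyclopropane, the less accessible isomer. A5 carries a gem-diester on C4, so one ester must be excised and the other converted into the aryl carbinol.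
- Comparison: both plans are formal [3+2] annulations through zwitterions and build two bonds and one ring, so they are equal in bond count. Both carry a gem-dicarbonyl that must be pruned, but in the chosen plan the surviving carbonyl only has to be reduced to C6, whereas here it must become C7 with its aryl group. The route from A5 to C7 is therefore longer than from 6, and step economy is worse.

Key step: step 3

Assumption: the phenol is carried as its triisopropylsilyl ether, and the ligand antipode named in step 3 is assumed to be the one leading to (1S,4R)-6; both antipodes are available and the choice would be fixed by a pilot run.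

## Route

Step 1
Reactants: 1 4-hydroxybenzaldehyde
Product: 2 4-(triisopropylsilyloxy)benzaldehyde
Conditions: TIPSCl, imidazole, DMF, 0 °C to rt
Reagents that add atoms: triisopropylsilyl chloride, CC(C)[Si](Cl)(C(C)C)C(C)C
Why: Imidazole-promoted silyl ether formation on the phenol; the bulky silyl group should resist the alkoxide of step 3 and the methoxide of step 4 and still leave with buffered fluoride at the end.

Step 2
Reactants: 2 4-(triisopropylsilyloxy)benzaldehyde; 3 Meldrum's acid (2,2-dimethyl-1,3-dioxane-4,6-dione)
Product: 4 2,2-dimethyl-5-{[4-(triisopropylsilyloxy)phenyl]methylidene}-1,3-dioxane-4,6-dione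
Conditions: piperidine (10 mol %), AcOH (10 mol %), toluene, 4 Å MS, rt; crystallisation
Reagents that add atoms: none
Why: Knoevenagel condensation of the very acidic 3 with the iminium of 2, with water removed by sieves; the product is crystallised and not chromatographed because alkylidene Meldrum's acids hydrolyse on silica, and the alkene has no geometry issue since both acyl arms are identical.

Step 3
Reactants: 4 2,2-dimethyl-5-{[4-(triisopropylsilyloxy)phenyl]methylidene}-1,3-dioxane-4,6-dione; 5 4-vinyl-1,3-dioxolan-2-one (racemic)
Product: 6 (1S,4R)-4-ethenyl-8,8-dimethyl-1-[4-(triisopropylsilyloxy)phenyl]-2,7,9-trioxaspiro[4.5]decane-6,10-dione (aryl and vinyl cis)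
Conditions: Pd2(dba)3·CHCl3 (2.5 mol %), (11bS)-N,N-bis[(1R)-1-phenylethyl]dinaphtho[2,1-d:1′,2′-f][1,3,2]dioxaphosphepin-4-amine (10 mol %), 5 (1.5 equiv), THF, 0 °C to rt
Reagents that add atoms: none
Why: Zerovalent palladium ionises the allylic C–O bond of 5 and the carbonate loses CO2, giving a zwitterionic π-allylpalladium alkoxide; the alkoxide adds reversibly to the benzylic carbon of 4 (O1–C2) and the stabilised carbanion then attacks the internal allyl carbon (C3–C4), releasing the catalyst. The closest known reaction type is the palladium-catalysed decarboxylative [3+2] cycloaddition of vinylethylene carbonates with doubly activated alkenes such as arylidene malononitriles. The oxolane ring closes in a 5-exo mode with the allyl π-system left outside the ring as the vinyl group; attack at the distal allyl carbon would need a seven-membered transition state and should be slower. C4 is set by the phosphoramidite, which differentiates the faces of the allyl unit, and both enantiomers of 5 converge because the unsubstituted allyl terminus allows π–σ–π interconversion before the C–C bond forms. C2 is set relative to C4 in the same ring-closing transition state: since the oxa-Michael step is reversible, the adduct that cyclises with aryl and vinyl both pseudo-equatorial, hence cis, should be selected. C3 is not stereogenic in 6 because the two acyl arms are equivalent. The step needs an acceptor electrophilic enough to trap the alkoxide despite the para donor, which the cyclic acylal provides, and the bulky silyl group keeps the vinylogous aryl silyl ether from attack by the alkoxide.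

Step 4
Reactants: 6 (1S,4R)-4-ethenyl-8,8-dimethyl-1-[4-(triisopropylsilyloxy)phenyl]-2,7,9-trioxaspiro[4.5]decane-6,10-dione
Product: 8 methyl (2R,3R,4R)-4-ethenyl-2-[4-(triisopropylsilyloxy)phenyl]oxolane-3-carboxylate, via malonic half-ester 7 (not isolated)
Conditions: NaOMe (1.05 equiv), MeOH–THF, 0 °C; AcOH, then DMSO, 110 °C; then NaOMe (0.3 equiv), MeOH, rt
Reagents that add atoms: sodium methoxide, [Na+].[O-]C
Why: Methoxide alcoholysis of the acylal gives 7 and acetone, and heating the free acid effects malonic half-ester decarboxylation. C3 becomes stereogenic here; because kinetic protonation is expected anti to the cis aryl and vinyl groups, catalytic methoxide is added to epimerise the ester to the thermodynamic isomer, trans to both neighbours, while C2 and C4 are untouched.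

Step 5
Reactants: 8 methyl (2R,3R,4R)-4-ethenyl-2-[4-(triisopropylsilyloxy)phenyl]oxolane-3-carboxylate
Product: 10 methyl (2R,3R,4R)-4-formyl-2-[4-(triisopropylsilyloxy)phenyl]oxolane-3-carboxylate, via secondary ozonide 9 (not isolated)
Conditions: O3, CH2Cl2, −78 °C (Sudan Red 7B end point); PPh3, −78 °C to rt; used crude
Reagents that add atoms: ozone, [O-][O+]=O
Why: Ozonolysis with reductive work-up; the terminal vinyl group should react far faster than the silyloxy arene and the dye end point guards against over-oxidation. PPh3 reduces 9 under neutral conditions, so C4 (now alpha to the aldehyde) keeps its trans relationship to C3, which is also the thermodynamic one.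

Step 6
Reactants: 10 methyl (2R,3R,4R)-4-formyl-2-[4-(triisopropylsilyloxy)phenyl]oxolane-3-carboxylate; 11 4-bromoanisole
Product: 13 methyl (2R,3R,4R)-4-[hydroxy(4-methoxyphenyl)methyl]-2-[4-(triisopropylsilyloxy)phenyl]oxolane-3-carboxylate (both C7 epimers), via 4-methoxyphenylmagnesium bromide 12 (not isolated)
Conditions: 11, Mg, THF, rt to 40 °C; then 10, THF, −78 °C; pH 7 buffer
Reagents that add atoms: none
Why: Grignard addition; at −78 °C 12 should add to the aldehyde much faster than to the hindered methyl ester. C7 forms without useful control (the Felkin–Anh model predicts mainly the unwanted epimer), which is acceptable because the centre is erased in step 7.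

Step 7
Reactants: 13 methyl (2R,3R,4R)-4-[hydroxy(4-methoxyphenyl)methyl]-2-[4-(triisopropylsilyloxy)phenyl]oxolane-3-carboxylate
Product: 14 methyl (2R,3R,4R)-4-(4-methoxybenzoyl)-2-[4-(triisopropylsilyloxy)phenyl]oxolane-3-carboxylate
Conditions: Dess–Martin periodinane, CH2Cl2, 0 °C to rt
Reagents that add atoms: none
Why: Dess–Martin oxidation of the secondary benzylic alcohol under non-epimerising conditions converges both C7 epimers on one aryl ketone; the ester, the silyl ether and the ring stereocentres should be inert.

Step 8
Reactants: 14 methyl (2R,3R,4R)-4-(4-methoxybenzoyl)-2-[4-(triisopropylsilyloxy)phenyl]oxolane-3-carboxylate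
Product: 15 methyl (2R,3R,4R)-4-[(S)-hydroxy(4-methoxyphenyl)methyl]-2-[4-(triisopropylsilyloxy)phenyl]oxolane-3-carboxylate
Conditions: (3aR)-1-methyl-3,3-diphenyltetrahydro-1H,3H-pyrrolo[1,2-c][1,3,2]oxazaborole ((R)-Me-CBS, 20 mol %), BH3·SMe2, THF, −20 °C; MeOH quench, aqueous work-up
Reagents that add atoms: none
Why: CBS reduction; the oxazaborolidine–borane complex binds the ketone oxygen and delivers hydride intramolecularly, and the (R)-catalyst is expected to give the (S)-carbinol when the aryl ring acts as the larger substituent. The Felkin–Anh preference of 14 (hydride anti to C3) points to the same face, so reagent and substrate should be matched; borane should not reduce the methyl ester at this temperature.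

Step 9
Reactants: 15 methyl (2R,3R,4R)-4-[(S)-hydroxy(4-methoxyphenyl)methyl]-2-[4-(triisopropylsilyloxy)phenyl]oxolane-3-carboxylate
Product: 16 [(2R,3S,4R)-4-[(S)-hydroxy(4-methoxyphenyl)methyl]-2-[4-(triisopropylsilyloxy)phenyl]oxolan-3-yl]methanol
Conditions: LiBH4, THF–MeOH, 0 °C to rt
Reagents that add atoms: none
Why: Ester reduction by LiBH4, which should leave the aryl silyl ether and the benzylic carbinol alone; no stereocentre is affected, and C6 appears as an alcohol only now, so it never needed protection.

Step 10
Reactants: 16 [(2R,3S,4R)-4-[(S)-hydroxy(4-methoxyphenyl)methyl]-2-[4-(triisopropylsilyloxy)phenyl]oxolan-3-yl]methanol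
Product: 17 [(2R,3S,4R)-4-[(S)-acetyloxy(4-methoxyphenyl)methyl]-2-[4-(triisopropylsilyloxy)phenyl]oxolan-3-yl]methyl acetate
Conditions: Ac2O, pyridine, DMAP (cat.), CH2Cl2, 0 °C to rt
Reagents that add atoms: acetic anhydride, CC(=O)OC(C)=O
Why: DMAP-catalysed acylation installs both acetates in one operation; the basic, non-ionising medium should keep the p-methoxybenzylic C7–O bond intact, so C7 retains its configuration.

Step 11
Reactants: 17 [(2R,3S,4R)-4-[(S)-acetyloxy(4-methoxyphenyl)methyl]-2-[4-(triisopropylsilyloxy)phenyl]oxolan-3-yl]methyl acetate
Product: 18 [(2R,3S,4R)-4-[(S)-acetyloxy(4-methoxyphenyl)methyl]-2-(4-hydroxyphenyl)oxolan-3-yl]methyl acetate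
Conditions: TBAF, AcOH, THF, 0 °C
Reagents that add atoms: none
Why: Fluoride-induced cleavage of the aryl silyl ether; acetic acid protonates the phenoxide as it forms, which should suppress acetyl transfer and phenoxide-assisted opening of the C2–O1 bond.

## Compound list

1 | 4-hydroxybenzaldehyde | O=Cc1ccc(O)cc1 | starting material
2 | 4-(triisopropylsilyloxy)benzaldehyde | O=Cc1ccc(O[Si](C(C)C)(C(C)C)C(C)C)cc1 | intermediate
3 | Meldrum's acid (2,2-dimethyl-1,3-dioxane-4,6-dione) | CC1(C)OC(=O)CC(=O)O1 | starting material
4 | 2,2-dimethyl-5-{[4-(triisopropylsilyloxy)phenyl]methylidene}-1,3-dioxane-4,6-dione | CC1(C)OC(=O)C(=Cc2ccc(O[Si](C(C)C)(C(C)C)C(C)C)cc2)C(=O)O1 | intermediate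
5 | 4-vinyl-1,3-dioxolan-2-one (racemic) | C=CC1COC(=O)O1 | starting material
6 | (1S,4R)-4-ethenyl-8,8-dimethyl-1-[4-(triisopropylsilyloxy)phenyl]-2,7,9-trioxaspiro[4.5]decane-6,10-dione | CC1(C)OC(=O)C2(C(=O)O1)[C@@H](C=C)CO[C@H]2c1ccc(O[Si](C(C)C)(C(C)C)C(C)C)cc1 | intermediate
7 | (2S,4R)-4-ethenyl-3-(methoxycarbonyl)-2-[4-(triisopropylsilyloxy)phenyl]oxolane-3-carboxylic acid (both C3 epimers) | C=C[C@H]1CO[C@@H](c2ccc(O[Si](C(C)C)(C(C)C)C(C)C)cc2)C1(C(=O)O)C(=O)OC | intermediate (not isolated)
8 | methyl (2R,3R,4R)-4-ethenyl-2-[4-(triisopropylsilyloxy)phenyl]oxolane-3-carboxylate | C=C[C@H]1CO[C@@H](c2ccc(O[Si](C(C)C)(C(C)C)C(C)C)cc2)[C@@H]1C(=O)OC | intermediate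
9 | methyl (2R,3R,4R)-2-[4-(triisopropylsilyloxy)phenyl]-4-(1,2,4-trioxolan-3-yl)oxolane-3-carboxylate (both epimers at the trioxolane carbon) | C1(OCOO1)[C@H]2CO[C@@H](c3ccc(O[Si](C(C)C)(C(C)C)C(C)C)cc3)[C@@H]2C(=O)OC | intermediate (not isolated)
10 | methyl (2R,3R,4R)-4-formyl-2-[4-(triisopropylsilyloxy)phenyl]oxolane-3-carboxylate | O=C[C@H]1CO[C@@H](c2ccc(O[Si](C(C)C)(C(C)C)C(C)C)cc2)[C@@H]1C(=O)OC | intermediate
11 | 4-bromoanisole | COc1ccc(Br)cc1 | starting material
12 | 4-methoxyphenylmagnesium bromide | COc1ccc([Mg]Br)cc1 | intermediate (not isolated)
13 | methyl (2R,3R,4R)-4-[hydroxy(4-methoxyphenyl)methyl]-2-[4-(triisopropylsilyloxy)phenyl]oxolane-3-carboxylate (both C7 epimers) | COc1ccc(C(O)[C@H]2CO[C@@H](c3ccc(O[Si](C(C)C)(C(C)C)C(C)C)cc3)[C@@H]2C(=O)OC)cc1 | intermediate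
14 | methyl (2R,3R,4R)-4-(4-methoxybenzoyl)-2-[4-(triisopropylsilyloxy)phenyl]oxolane-3-carboxylate | COc1ccc(C(=O)[C@H]2CO[C@@H](c3ccc(O[Si](C(C)C)(C(C)C)C(C)C)cc3)[C@@H]2C(=O)OC)cc1 | intermediate
15 | methyl (2R,3R,4R)-4-[(S)-hydroxy(4-methoxyphenyl)methyl]-2-[4-(triisopropylsilyloxy)phenyl]oxolane-3-carboxylate | COc1ccc([C@@H](O)[C@H]2CO[C@@H](c3ccc(O[Si](C(C)C)(C(C)C)C(C)C)cc3)[C@@H]2C(=O)OC)cc1 | intermediate
16 | [(2R,3S,4R)-4-[(S)-hydroxy(4-methoxyphenyl)methyl]-2-[4-(triisopropylsilyloxy)phenyl]oxolan-3-yl]methanol | COc1ccc([C@@H](O)[C@H]2CO[C@@H](c3ccc(O[Si](C(C)C)(C(C)C)C(C)C)cc3)[C@@H]2CO)cc1 | intermediate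
17 | [(2R,3S,4R)-4-[(S)-acetyloxy(4-methoxyphenyl)methyl]-2-[4-(triisopropylsilyloxy)phenyl]oxolan-3-yl]methyl acetate | COc1ccc([C@@H](OC(C)=O)[C@H]2CO[C@@H](c3ccc(O[Si](C(C)C)(C(C)C)C(C)C)cc3)[C@@H]2COC(C)=O)cc1 | intermediate
18 | [(2R,3S,4R)-4-[(S)-acetyloxy(4-methoxyphenyl)methyl]-2-(4-hydroxyphenyl)oxolan-3-yl]methyl acetate | COc1ccc([C@@H](OC(C)=O)[C@H]2CO[C@@H](c3ccc(O)cc3)[C@@H]2COC(C)=O)cc1 | target

## Step count and least certain steps

Total: 11 steps. Longest linear sequence: 11 steps, from 1 to 18; 3, 5 and 11 enter as commercial materials.

Step 3 (key step). The most likely failure is insufficient facial discrimination of the allyl unit by the ligand, since an unsubstituted carbonate paired with this acceptor is not an optimised case. Slow trapping of the alkoxide by the donor-substituted acceptor could also let the dipole decompose. Fallback by resolution: 4 and 5 are combined with Pd2(dba)3·CHCl3 and the achiral ligand 1,2-bis(diphenylphosphino)ethane to give the racemic cycloadduct F1. This is taken through the operations of step 4 to the racemic ester F2 and hydrolysed with Me3SnOH in 1,2-dichloroethane to the racemic acid F3. F3 is crystallised with 1-phenylethylamine (the antipode that brings down the (2R,3R,4R)-acid) as the diastereomeric salt F4. The acid F5 liberated from the salt with aqueous citric acid is methylated with Me3SiCHN2 in MeOH–toluene, which returns to the route at 8.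

Step 4. Epimerisation at C3 may be incomplete, because kinetic protonation after decarboxylation should occur anti to the cis aryl and vinyl groups. Methoxide may also induce beta-elimination across C3–C2 or remove the aryl silyl group. Fallback through a more acidic acyl derivative: 6 is opened with PhSH and Et3N in MeCN at 60 °C to the malonic half-thioester F6, which should decarboxylate under the amine. The resulting S-phenyl thioester F7 is equilibrated to the all-trans isomer with DBU, with no alkoxide needed. CF3CO2Ag in MeOH then converts F7 into 8.

Step 8. Facial selectivity may be poor because both ketone substituents are large, and the electron-rich aryl ketone may be reduced partly by uncatalysed borane. Fallback by substrate control: 14 is reduced with LiBH(s-Bu)3 in THF at −78 °C, where the Felkin–Anh preference (hydride anti to C3) alone should lead to 15.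

Step 6. The basic Grignard reagent may enolise the alpha-branched aldehyde and epimerise C4, or attack the methyl ester. Fallback with a non-basic organometallic: 10 is coupled with 4-iodoanisole under Nozaki–Hiyama–Kishi conditions (CrCl2, NiCl2 cat., DMF, rt), which should select the aldehyde and give 13.

Step 11. Fluoride may cause acetyl transfer or loss, and the unmasked phenoxide may open the C2–O1 bond. Fallback by reversing the protecting-group order: 16 is desilylated with TBAF to the triol F8 and peracetylated (Ac2O, pyridine) to the triacetate F9. The aryl acetate is then removed selectively by aminolysis with pyrrolidine in CH2Cl2 at 0 °C, which returns at 18.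

## Further compounds

F1 | step 3 | racemic 4-ethenyl-8,8-dimethyl-1-[4-(triisopropylsilyloxy)phenyl]-2,7,9-trioxaspiro[4.5]decane-6,10-dione (aryl and vinyl cis) | CC1(C)OC(=O)C2(C(=O)O1)[C@@H](C=C)CO[C@H]2c1ccc(O[Si](C(C)C)(C(C)C)C(C)C)cc1.CC1(C)OC(=O)C2(C(=O)O1)[C@H](C=C)CO[C@@H]2c1ccc(O[Si](C(C)C)(C(C)C)C(C)C)cc1
F2 | step 3 | racemic methyl 4-ethenyl-2-[4-(triisopropylsilyloxy)phenyl]oxolane-3-carboxylate (2,3-trans, 3,4-trans) | C=C[C@H]1CO[C@@H](c2ccc(O[Si](C(C)C)(C(C)C)C(C)C)cc2)[C@@H]1C(=O)OC.C=C[C@@H]1CO[C@H](c2ccc(O[Si](C(C)C)(C(C)C)C(C)C)cc2)[C@H]1C(=O)OC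
F3 | step 3 | racemic 4-ethenyl-2-[4-(triisopropylsilyloxy)phenyl]oxolane-3-carboxylic acid (2,3-trans, 3,4-trans) | C=C[C@H]1CO[C@@H](c2ccc(O[Si](C(C)C)(C(C)C)C(C)C)cc2)[C@@H]1C(=O)O.C=C[C@@H]1CO[C@H](c2ccc(O[Si](C(C)C)(C(C)C)C(C)C)cc2)[C@H]1C(=O)O
F4 | step 3 | 1-phenylethan-1-aminium (2R,3R,4R)-4-ethenyl-2-[4-(triisopropylsilyloxy)phenyl]oxolane-3-carboxylate (one diastereomer; the structure does not show the hand of the amine) | CC([NH3+])c1ccccc1.C=C[C@H]1CO[C@@H](c2ccc(O[Si](C(C)C)(C(C)C)C(C)C)cc2)[C@@H]1C(=O)[O-]
F5 | step 3 | (2R,3R,4R)-4-ethenyl-2-[4-(triisopropylsilyloxy)phenyl]oxolane-3-carboxylic acid | C=C[C@H]1CO[C@@H](c2ccc(O[Si](C(C)C)(C(C)C)C(C)C)cc2)[C@@H]1C(=O)O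
F6 | step 4 | (2S,4R)-4-ethenyl-3-[(phenylsulfanyl)carbonyl]-2-[4-(triisopropylsilyloxy)phenyl]oxolane-3-carboxylic acid (both C3 epimers) | C=C[C@H]1CO[C@@H](c2ccc(O[Si](C(C)C)(C(C)C)C(C)C)cc2)C1(C(=O)O)C(=O)Sc1ccccc1
F7 | step 4 | S-phenyl (2R,3R,4R)-4-ethenyl-2-[4-(triisopropylsilyloxy)phenyl]oxolane-3-carbothioate | C=C[C@H]1CO[C@@H](c2ccc(O[Si](C(C)C)(C(C)C)C(C)C)cc2)[C@@H]1C(=O)Sc1ccccc1
F0 | step 8 | none | none
F0 | step 6 | none | none
F8 | step 11 | [(2R,3S,4R)-4-[(S)-hydroxy(4-methoxyphenyl)methyl]-2-(4-hydroxyphenyl)oxolan-3-yl]methanol | COc1ccc([C@@H](O)[C@H]2CO[C@@H](c3ccc(O)cc3)[C@@H]2CO)cc1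
F9 | step 11 | [(2R,3S,4R)-2-(4-acetyloxyphenyl)-4-[(S)-acetyloxy(4-methoxyphenyl)methyl]oxolan-3-yl]methyl acetate | COc1ccc([C@@H](OC(C)=O)[C@H]2CO[C@@H](c3ccc(OC(C)=O)cc3)[C@@H]2COC(C)=O)cc1
A1 | alternative 1 | methyl (2R,3R,4R)-4-[(S)-(tert-butyldimethylsilyloxy)(4-methoxyphenyl)methyl]-2-[4-(triisopropylsilyloxy)phenyl]oxolane-3-carboxylate | COc1ccc([C@@H](O[Si](C)(C)C(C)(C)C)[C@H]2CO[C@@H](c3ccc(O[Si](C(C)C)(C(C)C)C(C)C)cc3)[C@@H]2C(=O)OC)cc1
A2 | alternative 1 | methyl (3R,4S)-4-(tert-butyldimethylsilyloxy)-2-diazo-4-(4-methoxyphenyl)-3-({[4-(triisopropylsilyloxy)phenyl]methoxy}methyl)butanoate | COc1ccc([C@@H](O[Si](C)(C)C(C)(C)C)[C@@H](COCc2ccc(O[Si](C(C)C)(C(C)C)C(C)C)cc2)C(=[N+]=[N-])C(=O)OC)cc1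
A3 | alternative 2 | {(3R,4S,5R)-4-[(tert-butyldiphenylsilyloxy)methyl]-5-[4-(triisopropylsilyloxy)phenyl]oxolan-3-yl}(4-methoxyphenyl)methanone | COc1ccc(C(=O)[C@H]2CO[C@@H](c3ccc(O[Si](C(C)C)(C(C)C)C(C)C)cc3)[C@@H]2CO[Si](c4ccccc4)(c4ccccc4)C(C)(C)C)cc1
A4 | alternative 2 | (4S)-4-[(E)-3-(tert-butyldiphenylsilyloxy)prop-1-enyl]-4-(4-methoxyphenyl)-2-[4-(triisopropylsilyloxy)phenyl]-1,3-dioxolane (both epimers at the acetal carbon) | COc1ccc([C@@]2(/C=C/CO[Si](c3ccccc3)(c3ccccc3)C(C)(C)C)COC(c3ccc(O[Si](C(C)C)(C(C)C)C(C)C)cc3)O2)cc1
A5 | alternative 3 | dimethyl (4S,5R)-5-[4-(tert-butyldimethylsilyloxy)phenyl]-4-[(tert-butyldiphenylsilyloxy)methyl]oxolane-3,3-dicarboxylate | COC(=O)C1(C(=O)OC)CO[C@@H](c2ccc(O[Si](C)(C)C(C)(C)C)cc2)[C@@H]1CO[Si](c2ccccc2)(c2ccccc2)C(C)(C)C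
A6 | alternative 3 | dimethyl (2S,3S)-2-[4-(tert-butyldimethylsilyloxy)phenyl]-3-[(tert-butyldiphenylsilyloxy)methyl]cyclopropane-1,1-dicarboxylate (aryl and silyloxymethyl cis) | COC(=O)C1(C(=O)OC)[C@H](c2ccc(O[Si](C)(C)C(C)(C)C)cc2)[C@@H]1CO[Si](c2ccccc2)(c2ccccc2)C(C)(C)C
A7 | alternative 3 | formaldehyde | C=O
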